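**Retrosynthetic overview**
- The last C–C bond is C12–C13. A B-alkyl Suzuki coupling joins a bicyclic 9β-vinyl-8α-carbinol to an E-vinyl iodide made from geranyl bromide by carboalumination.
- The 8α-OH and the 9β-carbon chain are set on a cis-fused C7-enone: conjugate vinylation from its convex β face, then anti bromohydrin formation. The temporary C7 carbonyl is removed through its enol triflate.
- Ring A (C1–C2–C3–C4–C5–C10) is cut at C4–C5. This bond is made by an Fe–H (MHAT) radical conjugate addition inside a monocyclic 4,4-disubstituted cyclohexenone.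
- Ring order: ring B first (asymmetric Michael/aldol annulation of racemic melonal with methyl vinyl ketone, which sets quaternary C10), ring A last.
- Enabling feature: C4 is a gem-dimethyl carbon, so it can be generated as a tertiary radical from a prenyl C3=C4 bond. It is bonded to fusion carbon C5, and C5–H is syn to the C10 methyl (cis A/B fusion). A C1–C3 tether anchored on C10 therefore delivers C4 to its own face of C5, which is the β-carbon of a carbonyl placed at C7 of ring B.

Key step: step 3

Remark: locants follow drimane usage (ring A = C1–C5 + C10; ring B = C5–C10; C4 gem-dimethyl, C10 angular CH3, C8 carbinol, C9 side-chain carbon, side chain C11, C12 …; β = face of the C10 methyl); read this way the SMILES has 5β-H, 9α-H and 8α-OH, that is a cis-fused decalin, (1R,2R,4aR,8aS).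

**Step 1**
Reactants: 1 (±)-2,6-dimethylhept-5-enal (melonal); 2 but-3-en-2-one (methyl vinyl ketone)
Product: 4 (4R)-4-methyl-4-(4-methylpent-3-enyl)cyclohex-2-en-1-one, via keto aldehyde 3 (not isolated)
Conditions: chiral trans-cyclohexane-1,2-diamine / trans-cyclohexane-1,2-dicarboxylic acid salt (30 mol %, the enantiomer selected to give R), i-PrOH, rt
Reagents that add atoms: none
Why: Enamine Michael addition of the α-branched aldehyde to the vinyl ketone followed by intramolecular aldol condensation (asymmetric Robinson-type annulation) should close ring B; the stereocentre of racemic 1 is erased in the enamine, so both enantiomers converge, and the catalyst-shielded enamine face sets quaternary C10.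

**Step 2**
Reactants: 4 (4R)-4-methyl-4-(4-methylpent-3-enyl)cyclohex-2-en-1-one
Product: 6 (4R)-4,6-dimethyl-4-(4-methylpent-3-enyl)cyclohex-2-en-1-one (C6 epimers), via lithium dienolate 5 (not isolated)
Conditions: LDA, THF, −78 °C; MeI, −78 → 0 °C
Reagents that add atoms: iodomethane, CI
Why: Kinetic α′-deprotonation (no γ-H exists at quaternary C10) and SN2 methylation of the cross-conjugated enolate install the future C8 methyl; the new centre needs no control because it becomes sp2 in step 4.

**Step 3**
Reactants: 6 (4R)-4,6-dimethyl-4-(4-methylpent-3-enyl)cyclohex-2-en-1-one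
Product: 7 cis-fused 4,4,8,10-tetramethyl-5βH-decalin-7-one (10β-CH3; C8 epimers)
Conditions: Fe(acac)3 (0.3 equiv), PhSiH3 (2.5 equiv), EtOH, 0.02 M, 60 °C
Reagents that add atoms: none
Why: Fe(acac)3/PhSiH3 forms an iron hydride that transfers H• to C3 of the electron-rich C3=C4 bond (Markovnikov MHAT), the nucleophilic tertiary C4 radical adds to C5, the β-carbon of the enone, and the α-keto radical is reduced to an iron enolate and protonated by EtOH. The closest known reaction type is the iron-catalysed reductive olefin coupling (MHAT Giese reaction) of unactivated alkenes with enones, established in its intramolecular form and for the making of quaternary carbons. Ring A closes 6-exo-trig through the new C4–C5 bond. C5 is controlled by the tether: the C1–C3 chain stands on the α face of quaternary C10 and the radical must attack perpendicular to the enone plane, so C4 can bond only to the α face of C5 and C5–H ends syn to the C10 methyl (cis fusion), while C4 is not stereogenic and the C8 epimers are carried on. The step needs H• transfer to the alkene rather than to the enone, and ring closure faster than capture of the radical by a second H•; the polarity match of donor alkene and acceptor enone, the gem-disubstituent effect of C10 and high dilution should secure both. Other ring sizes should not compete because C5 is the only electrophilic carbon within reach of C4.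

**Step 4**
Reactants: 7 cis-fused 4,4,8,10-tetramethyl-5βH-decalin-7-one
Product: 9 cis-fused 4,4,8,10-tetramethyl-5βH-decal-8-en-7-one, via α-chloro ketone 8 (not isolated)
Conditions: SO2Cl2, CH2Cl2, 0 °C; evaporate; Li2CO3, LiBr, DMF, 120 °C
Reagents that add atoms: none
Why: α-Chlorination through the more substituted enol followed by dehydrochlorination gives the conjugated 2-methyl enone and funnels both C8 epimers into one compound; C5 is β to the carbonyl and C10 is quaternary, so neither can epimerise.

**Step 5**
Reactants: 9 cis-fused 4,4,8,10-tetramethyl-5βH-decal-8-en-7-one; 10 vinylmagnesium bromide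
Product: 12 9β-vinyl-4,4,8,10-tetramethyl-5βH-decal-7-en-7-yl triflate, via magnesium enolate 11 (not isolated)
Conditions: CuBr·SMe2 (20 mol %), THF/DMPU, −78 → −30 °C; PhNTf2, −78 °C → rt
Reagents that add atoms: N-phenylbis(trifluoromethanesulfonimide), O=S(=O)(N(c1ccccc1)S(=O)(=O)C(F)(F)F)C(F)(F)F
Why: Copper-catalysed 1,4-addition should occur axially at C9 from the convex β face, anti to the pseudoaxial C1 methylene on C10 (ring A and the C4 methyls screen the α face), which sets C9, and O-triflation of the regiodefined enolate fixes the C7=C8 double bond.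

**Step 6**
Reactants: 12 9β-vinyl-4,4,8,10-tetramethyl-5βH-decal-7-en-7-yl triflate
Product: 13 9β-vinyl-4,4,8,10-tetramethyl-5βH-decal-7-ene
Conditions: Pd(OAc)2 (5 mol %), PPh3, HCO2H, n-Bu3N, DMF, 60 °C
Reagents that add atoms: none
Why: Oxidative addition of Pd(0) into the C7–OTf bond, formate decarboxylation and C–H reductive elimination (Pd-catalysed formate reduction of an enol triflate) remove the temporary C7 oxygen without touching a stereocentre.

**Step 7**
Reactants: 13 9β-vinyl-4,4,8,10-tetramethyl-5βH-decal-7-ene
Product: 14 7β-bromo-9β-vinyl-4,4,8,10-tetramethyl-5βH-decalin-8α-ol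
Conditions: NBS, acetone/H2O 4:1, 0 °C, dark
Reagents that add atoms: N-bromosuccinimide, O=C1CCC(=O)N1Br; water, O
Why: Bromohydrin formation is chemoselective for the electron-rich trisubstituted C7=C8 bond over the vinyl group; the bromonium ion forms on the open β face and water opens it anti at tertiary C8 (Markovnikov, trans-diaxial), which sets 8α-OH/8β-CH3.

**Step 8**
Reactants: 14 7β-bromo-9β-vinyl-4,4,8,10-tetramethyl-5βH-decalin-8α-ol
Product: 15 (1R,2R,4aR,8aS)-1-ethenyl-2,5,5,8a-tetramethyldecahydronaphthalen-2-ol (9β-vinyl-8α-ol)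
Conditions: n-Bu3SnH, AIBN (cat.), toluene, 80 °C
Reagents that add atoms: none
Why: Radical chain hydrodebromination replaces C7–Br by H; C8 and C9 are not involved, and the C7 radical has only disfavoured 4-exo/5-endo paths to the vinyl group.

**Step 9**
Reactants: 16 1-(trimethylsilyl)propyne; 17 geranyl bromide
Product: 19 (E)-trimethyl(6,10-dimethylundeca-5,9-dien-1-ynyl)silane, via lithiated silylpropyne 18 (not isolated)
Conditions: n-BuLi, THF, −78 → −20 °C; 17, −78 °C → rt
Reagents that add atoms: none
Why: Propargylic lithiation and SN2 alkylation at the primary allylic carbon keep the E double bond of the geranyl unit.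

**Step 10**
Reactants: 19 (E)-trimethyl(6,10-dimethylundeca-5,9-dien-1-ynyl)silane
Product: 20 (E)-6,10-dimethylundeca-5,9-dien-1-yne
Conditions: K2CO3 (cat.), MeOH, rt
Reagents that add atoms: none
Why: Base-catalysed methanolysis of the alkynyl C–Si bond (protiodesilylation) frees the terminal alkyne and leaves the alkenes untouched.

**Step 11**
Reactants: 20 (E)-6,10-dimethylundeca-5,9-dien-1-yne
Product: 22 (1E,5E)-1-iodo-2,6,10-trimethylundeca-1,5,9-triene, via vinylalane 21 (not isolated)
Conditions: Me3Al, Cp2ZrCl2 (0.25 equiv), CH2Cl2, 0 °C → rt; I2, THF, −30 °C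
Reagents that add atoms: trimethylaluminium, C[Al](C)C; iodine, II
Why: Negishi zirconium-catalysed syn-carboalumination puts CH3 on the internal and Al on the terminal alkyne carbon, and iodinolysis with retention gives the E-trisubstituted vinyl iodide.

**Step 12**
Reactants: 15 (1R,2R,4aR,8aS)-1-ethenyl-2,5,5,8a-tetramethyldecahydronaphthalen-2-ol; 22 (1E,5E)-1-iodo-2,6,10-trimethylundeca-1,5,9-triene
Product: 24 (1R,2R,4aR,8aS)-2,5,5,8a-tetramethyl-1-[(3E,7E)-4,8,12-trimethyltrideca-3,7,11-trienyl]decahydronaphthalen-2-ol (target), via B-alkyl-9-BBN 23 (not isolated)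
Conditions: 9-BBN-H (2.2 equiv), THF, rt; 22, PdCl2(dppf) (5 mol %), AsPh3, aq NaOH, THF/DMF, rt → 40 °C
Reagents that add atoms: none
Why: Anti-Markovnikov hydroboration of the only alkene in 15, then B-alkyl Suzuki–Miyaura coupling with retention of the E geometry, forms C12–C13; the free tertiary alcohol and the trisubstituted alkenes of 22 are tolerated and no stereocentre is touched.

**Compound list**

| No. | Name | SMILES | Role |
|---|---|---|---|
| 1 | (±)-2,6-dimethylhept-5-enal | CC(C)=CCCC(C)C=O | starting material |
| 2 | but-3-en-2-one | C=CC(C)=O | starting material |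
| 3 | (2R)-2-methyl-2-(4-methylpent-3-enyl)-5-oxohexanal | O=C[C@](C)(CCC=C(C)C)CCC(C)=O | intermediate |
| 4 | (4R)-4-methyl-4-(4-methylpent-3-enyl)cyclohex-2-en-1-one | O=C1C=C[C@](C)(CCC=C(C)C)CC1 | intermediate |
| 5 | lithium (4R)-4-methyl-4-(4-methylpent-3-enyl)cyclohexa-1,5-dien-1-olate | [Li+].[O-]C=1C=C[C@](C)(CCC=C(C)C)CC=1 | intermediate |
| 6 | (4R)-4,6-dimethyl-4-(4-methylpent-3-enyl)cyclohex-2-en-1-one (C6 epimers) | O=C1C=C[C@](C)(CCC=C(C)C)CC1C | intermediate |
| 7 | cis-fused 4,4,8,10-tetramethyl-5βH-decalin-7-one (C8 epimers) | CC1C[C@@]2(C)CCCC(C)(C)[C@H]2CC1=O | intermediate |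
| 8 | 8-chloro derivative of 7 | CC1(Cl)C[C@@]2(C)CCCC(C)(C)[C@H]2CC1=O | intermediate |
| 9 | cis-fused 4,4,8,10-tetramethyl-5βH-decal-8-en-7-one | CC1=C[C@@]2(C)CCCC(C)(C)[C@H]2CC1=O | intermediate |
| 10 | vinylmagnesium bromide | C=C[Mg]Br | starting material |
| 11 | bromomagnesium C7 enolate of the 9β-vinyl ketone | C=C[C@@H]1[C@@]2(C)CCCC(C)(C)[C@H]2CC([O-])=C1C.[Mg+2].[Br-] | intermediate |
| 12 | 9β-vinyl-4,4,8,10-tetramethyl-5βH-decal-7-en-7-yl triflate | C=C[C@@H]1[C@@]2(C)CCCC(C)(C)[C@H]2CC(OS(=O)(=O)C(F)(F)F)=C1C | intermediate |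
| 13 | 9β-vinyl-4,4,8,10-tetramethyl-5βH-decal-7-ene | C=C[C@@H]1[C@@]2(C)CCCC(C)(C)[C@H]2CC=C1C | intermediate |
| 14 | 7β-bromo-9β-vinyl-4,4,8,10-tetramethyl-5βH-decalin-8α-ol | C=C[C@@H]1[C@@]2(C)CCCC(C)(C)[C@H]2C[C@H](Br)[C@@]1(C)O | intermediate |
| 15 | (1R,2R,4aR,8aS)-1-ethenyl-2,5,5,8a-tetramethyldecahydronaphthalen-2-ol | C=C[C@@H]1[C@@]2(C)CCCC(C)(C)[C@H]2CC[C@@]1(C)O | intermediate |
| 16 | 1-(trimethylsilyl)propyne | CC#C[Si](C)(C)C | starting material |
| 17 | geranyl bromide | CC(C)=CCC/C(C)=C/CBr | starting material |
| 18 | [3-(trimethylsilyl)prop-2-ynyl]lithium | [Li]CC#C[Si](C)(C)C | intermediate |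
| 19 | (E)-trimethyl(6,10-dimethylundeca-5,9-dien-1-ynyl)silane | CC(C)=CCC/C(C)=C/CCC#C[Si](C)(C)C | intermediate |
| 20 | (E)-6,10-dimethylundeca-5,9-dien-1-yne | CC(C)=CCC/C(C)=C/CCC#C | intermediate |
| 21 | dimethyl[(1E,5E)-2,6,10-trimethylundeca-1,5,9-trienyl]alane | CC(C)=CCC/C(C)=C/CC/C(C)=C/[Al](C)C | intermediate |
| 22 | (1E,5E)-1-iodo-2,6,10-trimethylundeca-1,5,9-triene | CC(C)=CCC/C(C)=C/CC/C(C)=C/I | intermediate |
| 23 | B-[2-(8α-hydroxy bicycle-9β-yl)ethyl]-9-BBN | C12CCCC(CCC1)B2CC[C@@H]3[C@@]4(C)CCCC(C)(C)[C@H]4CC[C@@]3(C)O | intermediate |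
| 24 | (1R,2R,4aR,8aS)-2,5,5,8a-tetramethyl-1-[(3E,7E)-4,8,12-trimethyltrideca-3,7,11-trienyl]decahydronaphthalen-2-ol | CC(C)=CCC/C(C)=C/CC/C(C)=C/CC[C@@H]1[C@@]2(C)CCCC(C)(C)[C@H]2CC[C@@]1(C)O | target |

**Step count**
Total steps: 12. Longest linear sequence: 9 steps (steps 1–8 and 12). Steps 9–11 are a convergent three-step branch.

**Steps most likely to fail**

1. **Step 1.** The catalyst may discriminate poorly between the two enamine geometries (CH3 against CH2R on the α-carbon), which would erode the enantioselectivity at C10. The Michael addition of the hindered enamine may also be slow.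
   - The fallback sets the centre by desymmetrisation instead. It sets out from 1 and 2.
   - A base-mediated Robinson annulation (KOH, EtOH) gives racemic 4-methyl-4-(4-methylpent-3-enyl)cyclohex-2-en-1-one F1.
   - Kinetic silylation (LDA, TMSCl) gives the silyl dienol ether F2.
   - Saegusa–Ito oxidation (Pd(OAc)2, MeCN) gives the achiral 4-methyl-4-(4-methylpent-3-enyl)cyclohexa-2,5-dien-1-one F3.
   - Enantioselective conjugate reduction of one of its two enantiotopic C=C bonds returns to 4. This uses an ene-reductase of the old-yellow-enzyme family with NADPH recycling in buffer at 30 °C.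

2. **Step 3.** The tertiary radical may capture a hydrogen atom early (plain hydrogenation of the prenyl bond), or the enone may be reduced in a conjugate sense, before the congested C4–C5 bond can form.
   - The fallback uncouples radical generation from the hydride source. It sets out from 6.
   - Markovnikov addition of HBr (CH2Cl2, −78 °C) gives the tertiary bromide (4R)-4-(4-bromo-4-methylpentyl)-4,6-dimethylcyclohex-2-en-1-one F4.
   - A tin hydride chain cyclisation (n-Bu3SnH and AIBN added by syringe pump to refluxing benzene) keeps the hydrogen donor scarce and returns to 7.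

3. **Step 5.** 1,2-Addition or enolisation may win over 1,4-addition at the neopentyl β-carbon of the α-methyl enone. O-triflation of the hindered enolate may also be incomplete.
   - The fallback moves the C–C bond formation to an allylic substitution. It sets out from 9.
   - Luche reduction (NaBH4, CeCl3, MeOH), with hydride delivery from the convex β face, gives the 7α-allylic alcohol F5.
   - Esterification (picolinic acid, DCC, DMAP) gives its picolinate F6.
   - Anti-SN2′ substitution with vinylMgBr/CuBr·SMe2 delivers the vinyl group to the β face of C9 and shifts the double bond to C7=C8. This comes back to the route at 13, so steps 5 and 6 are bypassed.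

**Further compounds**
F1 | step 1 | (±)-4-methyl-4-(4-methylpent-3-enyl)cyclohex-2-en-1-one | O=C1C=CC(C)(CCC=C(C)C)CC1
F2 | step 1 | trimethyl{[4-methyl-4-(4-methylpent-3-enyl)cyclohexa-1,5-dien-1-yl]oxy}silane | C[Si](C)(C)OC1=CCC(C)(CCC=C(C)C)C=C1
F3 | step 1 | 4-methyl-4-(4-methylpent-3-enyl)cyclohexa-2,5-dien-1-one | O=C1C=CC(C)(CCC=C(C)C)C=C1
F4 | step 3 | (4R)-4-(4-bromo-4-methylpentyl)-4,6-dimethylcyclohex-2-en-1-one | O=C1C=C[C@](C)(CCCC(C)(C)Br)CC1C
F5 | step 5 | cis-fused 4,4,8,10-tetramethyl-5βH-decal-8-en-7α-ol | CC1=C[C@@]2(C)CCCC(C)(C)[C@H]2C[C@H]1O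
F6 | step 5 | picolinate of the 7α-allylic alcohol | CC1=C[C@@]2(C)CCCC(C)(C)[C@H]2C[C@H]1OC(=O)c1ccccn1
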